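The amounts in amber and red are equal, 0.050 M of Z on 50 µM of X; amber is fed over 30 h and stays at −10 °C, while red is fed over 10 h and goes to 10 °C at 10 h.

| flask | Z | X | temperature | remark | time |
|---|---|---|---|---|---|
| summer | 0.050 M (fed, over 10 h) | 34 µM | −15 °C | run made earlier; the fed solution adds 0.20 times the starting volume |  |
| autumn | 0.050 M (fed, over 10 h) | 75 µM | 0 °C | run made earlier; the fed solution adds 0.20 times the starting volume |  |
| dusk | 0.10 M (fed, over 10 h) | 50 µM | −15 °C | run made earlier; the fed solution adds 0.20 times the starting volume |  |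
| amber | 0.050 M (fed, over 30 h) | 50 µM |  | at −10 °C throughout; the fed solution adds 0.20 times the starting volume | 4.0 d |
| red | 0.050 M (fed, over 10 h) | 50 µM |  | at −10 °C until 10 h, from then on at 10 °C; the fed solution adds 0.20 times the starting volume | 4.0 d |

summer run (percent of the Z charged)

| time / d | D / % | E / % |
|---|---|---|
| 0.625 | 24.1 | 13.3 |
| 1.25 | 25.5 | 32.3 |
| 2.08 | 19.9 | 42.6 |
| 2.50 | 17.9 | 45.1 |
| 3.00 | 16.8 | 46.5 |

autumn run (percent of the Z charged)

| time / h | D / % | E / % |
|---|---|---|
| 10.0 | 25.1 | 37.4 |
| 20.0 | 24.5 | 51.9 |
| 30.0 | 24.8 | 53.0 |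
| 40.0 | 25.8 | 51.7 |

dusk run (percent of the Z charged)

| time / d | D / % | E / % |
|---|---|---|
| 0.250 | 11.9 | 1.8 |
| 0.500 | 25.6 | 9.7 |
| 0.833 | 28.9 | 22.9 |
| 1.67 | 23.1 | 36.0 |
| 3.00 | 15.7 | 37.9 |

(scatter of a reading: 0.5 percentage points)

- percentages count the Z that a species holds: one Q counts as two
- every charge counts on the volume at the start, and the solution that is fed holds the whole dose
- steps under discussion: Z <-> G; Z + X -> X + D; X + G -> X + E; Z + D -> Q; D <-> J
- in a conversion G counts as not yet reacted
- percentages count the whole charge, also what has not yet gone in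

- the winner by share of D in all that became D or E or J or Q; "neither" if no more than 2 percentage points parts them (amber / red / neither)
- share of D in all that became D or E or J or Q, amber
- share of D in all that became D or E or J or Q, red

Two views part here. The split view reads the selectivity, the share asked for, off the branch where Z goes either to D or through G to E. Late E reads 46.5% in summer at −15 °C and 53.0% in autumn at 0 °C, so on this view warming is dear. The forecast stands here: amber 21%, red 24%, red narrowly ahead; it lets D relax to J as well, but with “warming while much Z and G remain pushes E” to about 60%.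

The balance view, my own, gives E no such rise: it borrows late E from the earlier runs and lets what stands beside D carry the warming. Call ρ the remainder ratio: the charge outside D and E, over D, late in a run. As readings, ρ is 2.18 in summer and 0.872 in autumn, so its decimal logarithm falls by 0.399 over that span. A straight line in the logarithm puts ρ at 1.61 for −10 °C and at 0.473, the remainder ratio at 10 °C. D is then what is not E, divided by one plus ρ. With summer's E for amber and autumn's for red, a crude borrowing, I get amber 20.5% and red 31.9%, higher than the forecast's red.

The simulation gives red: amber 16.8%, red 30.9%. The forecast's red stands and its amber lies within the tolerance, but its red is 7 points too low, with E ending at 50.5% in red, not near 60%.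

    Z ⇌ G (K = 3.50, k = 0.190 h⁻¹, Ea = 85.0 kJ mol⁻¹, ΔH = −7.00 kJ mol⁻¹)
    Z + X → X + D (k = 3200 M⁻¹ h⁻¹, Ea = 42.0 kJ mol⁻¹)
    X + G → X + E (k = 3300 M⁻¹ h⁻¹, Ea = 47.0 kJ mol⁻¹)
    Z + D → Q (k = 2.10 M⁻¹ h⁻¹, Ea = 45.0 kJ mol⁻¹)
    D ⇌ J (K = 1.60, k = 0.0420 h⁻¹, Ea = 83.0 kJ mol⁻¹, ΔH = −56.0 kJ mol⁻¹)
    (constants at −10 °C)

In amber the main reason for the share is the undoing of J into D: with that return taken away, amber gives 1.88% instead of 16.8%. J ends lower in red than in amber, 8.10% against 26.5%, so J is the species to watch. The split view has its region where X moves: the neighbour, red with 1.3 × 10⁻⁴ M of X, ends with E at 33.3%. There, ρ at 10 °C turns that E into D of 45.3%; the computed flask gives 46.2%.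

Readings and results are calculated for substances that don't exist; the scatter is artificial.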